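All runs are calculated from invented constants, noise included.

Ask which flask holds the most Prd2 at the end. The answer turns on two times, both read from the eta run.

| flask | Sbt | Rgt | Rgt2 | temperature | remark | time |
|---|---|---|---|---|---|---|
| epsilon | 13 mM | 0.67 equiv | 1.1 equiv | 42 °C | run made earlier |  |
| eta | 13 mM | 1.5 equiv | 1.1 equiv | 70 °C | run made earlier |  |
| zeta | 13 mM | 1 equiv | 2.2 equiv | 42 °C | run made earlier |  |
| dusk | 13 mM | 1.00 equiv | 1.10 equiv | 30 °C |  | 3.0 h |
| spring | 13 mM | 1.00 equiv | 1.10 equiv | 55 °C |  | 3.0 h |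
| winter | 13 mM | 1.00 equiv | 1.10 equiv | 80 °C |  | 3.0 h |

- epsilon (time / min: Prd2 / %, Sbt / %): 8.00: 0.2, 70.1; 12.0: 0.1, 60.3; 15.0: 0, 54.6; 30.0: 0.7, 33.0; 40.0: 2.0, 26.2; 60.0: 3.5, 16.2; 90.0: 3.2, 7.2
- eta (time / min: Prd2 / %, Sbt / %): 1.33: 0, 66.5; 4.00: 0, 34.2; 6.00: 1.8, 22.8; 12.0: 4.3, 8.6; 15.0: 7.4, 5.2; 20.0: 8.0, 2.4; 25.0: 10.0, 1.1
- zeta (time / min: Prd2 / %, Sbt / %): 8.00: 0, 58.8; 30.0: 2.9, 21.3; 40.0: 4.3, 14.7; 60.0: 6.8, 5.8; 90.0: 8.9, 1.4

(readings scatter by 1 percentage point)

* the flask that comes out highest in amount of Prd2, in percent of the Sbt charged, or "all alike" when all lie within 1.5 percentage points (dusk / spring / winter / all alike)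
* Prd2 at the end, in percent of the Sbt charged, dusk
* Prd2 at the end, in percent of the Sbt charged, spring
* Prd2 at the end, in percent of the Sbt charged, winter

First take the half-life of Sbt in the eta run, from its readings at 4.00 min and 12.0 min:

half-life = 4.02 min

Then take the charge time, the time in which the late Prd2 rate of that run would turn one whole charge into Prd2, from its readings at 12.0 min and 25.0 min:

charge time = 228 min

Both are readings and carry their scatter. The charge time is longer by a factor of 56.7, so treat late Prd2 in the eta run as drawn from a stock that Sbt has already become. At 25.0 min that run reads 1.1% Sbt and 10.0% Prd2, which leaves 88.9% unseen.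

Now look at the order in Rgt2. With twice the Rgt2, the zeta run reads twice the Prd2 of the epsilon run at 60.0 min, though it also has more Rgt. So let the charge time stretch inversely with the Rgt2 charge.

Use the line as a mark: held at the eta rate over 3.0 h, it gives 78.9%. Winter is hotter than the eta run and has less Rgt, so the mark is an estimate and not a bound; but a stock shrinks as it is drawn, so my own reckoning puts winter below that mark. Name winter highest all the same, since Prd2 climbed ten times as fast in the eta run as in the epsilon run, though those two runs differ in Rgt as well as in temperature.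

The forecast says winter, with 3%, 20% and 68% for dusk, spring and winter. Its ground: “Prd2 appears only after a lag, so it comes slowly from an intermediate”. Its winter number is what a straight line through the last two eta readings gives.

The flasks give 5.65% in dusk, 19.8% in spring and 29.0% in winter, so winter leads.

    Sbt + Rgt → Imd (k = 10.0 L mol⁻¹ min⁻¹, Ea = 49.0 kJ mol⁻¹)
    Rgt2 + Imd → Prd2 (k = 2.40 L mol⁻¹ min⁻¹, Ea = 54.0 kJ mol⁻¹)
    Sbt + Prd2 ⇌ Imd2, settled at all times (K = 49.0 L mol⁻¹, ΔH = −33.0 kJ mol⁻¹)
    Sbt + Rgt2 → Sdp (k = 15.0 L mol⁻¹ min⁻¹, Ea = 66.0 kJ mol⁻¹)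
    2 Sbt → Prd (k = 5.90 L mol⁻¹ min⁻¹, Ea = 46.0 kJ mol⁻¹)
    (constants at 80 °C)

Winter stands at 29.0% against the mark of 78.9%. By 0.600 h in winter, Sbt + Rgt2 to Sdp has 99.9% of its turnover up to the asked time behind it, and Rgt2 + Imd to Prd2 has 48% of its own. At 3.00 h winter holds 48.0% Sdp and 3.34% Imd. Scaled to 0.440 equiv of Rgt2, the neighbour of winter has a mark of 31.6%; it gives 15.9%, with 30.1% still Imd and 6.00% of its own Rgt2 charge left.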